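**Plan**

- Retrosynthesis: the three O–Si bonds are cut last, then the C2–C3 bond of the pyranone ring (ring C). That cut is open because C2 is at the aldehyde oxidation level, held between O1 and the C3 methylene that is alpha to the C4 ketone. O1–C2–C3–C4 therefore maps onto an aryl aldehyde acetal that bridges the ring-A phenol oxygen and the enol oxygen at C4.
- This acetal, a 4-methylene-4H-1,3-benzodioxine, is cut at its exocyclic C=CH2 (lactone methylenation) and at both acetal C–O bonds (2,4,6-trihydroxybenzoic acid plus ring-B aldehyde). The aldehyde is cut at C–CHO and at the aryl–geranyl bond.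
- Forward: the geranyl chain is joined to ring B first, then the aldehyde is made and tied to ring A as a temporary 1,3-benzodioxin-4-one ring, which is methylenated. Ring C arises last, when the dioxine ring is traded for the pyranone ring by a [1,3] oxygen-to-carbon shift.
- Stereochemistry: C2 (S) is the only stereocentre. It is set in the rearrangement by a chiral counter-anion on a planar oxocarbenium ion, so the racemic acetal converges. The E-olefin is bought with geranyl bromide.

Key step: step 8

**Remarks**

- Abbreviations: geranyl = (2E)-3,7-dimethylocta-2,6-dien-1-yl; TBS = tert-butyldimethylsilyl; TMS = trimethylsilyl; IDPi = BINOL-derived imidodiphosphorimidate.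
- Assumption: the sense of induction of the chiral catalyst in step 8 cannot be predicted with confidence. The enantiomer that proves to give the 2S series is to be used.
- Assumption: acid 7 is sold as the monohydrate and is dried azeotropically with toluene before step 4.

**Route**

Step 1
Reactants: 1 4-bromophenol; 2 geranyl bromide
Product: 3 4-bromo-2-geranylphenol
Conditions: 1 (2 equiv), NaH (2 equiv), toluene, 0 °C → rt; then 2 (1 equiv), rt, dark
Reagents that add atoms: none
Why: Ortho-selective C-alkylation of a sodium phenoxide in a non-polar solvent (ambident phenoxide alkylation): the aggregated ion pair shields oxygen, bromine blocks the para position, SN2 attack at the primary allylic carbon keeps the E-olefin, and the excess phenol limits double alkylation.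

Step 2
Reactants: 3 4-bromo-2-geranylphenol
Product: 4 tert-butyl(4-bromo-2-geranylphenoxy)dimethylsilane
Conditions: TBSCl, imidazole, DMF, rt
Reagents that add atoms: tert-butyldimethylsilyl chloride, CC(C)(C)[Si](C)(C)Cl
Why: Standard silylation of a phenol with a silyl chloride and imidazole, giving the silyl ether that masks the acidic OH during lithiation and is kept until the last step.

Step 3
Reactants: 4 tert-butyl(4-bromo-2-geranylphenoxy)dimethylsilane
Product: 6 3-geranyl-4-(tert-butyldimethylsilyloxy)benzaldehyde, via aryllithium 5 (not isolated)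
Conditions: n-BuLi, THF, −78 °C; DMF, −78 → 0 °C; aq. NH4Cl
Reagents that add atoms: N,N-dimethylformamide, CN(C)C=O
Why: Bromine–lithium exchange followed by formylation with DMF (Bouveault aldehyde synthesis); exchange at −78 °C is far faster than deprotonation of the benzylic–allylic CH2, and lithium para to the siloxy group cannot start a retro-Brook shift.

Step 4
Reactants: 7 2,4,6-trihydroxybenzoic acid
Product: 8 trimethylsilyl 2,4,6-tris(trimethylsilyloxy)benzoate
Conditions: HMDS (3 equiv), TMSCl (cat.), THF, rt → 40 °C; evaporate, hexane, filter under Ar; used crude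
Reagents that add atoms: hexamethyldisilazane, C[Si](C)(C)N[Si](C)(C)C
Why: Exhaustive trimethylsilylation of the acid and the three phenols with HMDS; the silyl ester stops decarboxylation of the phloroglucinol carboxylic acid and supplies the silyl leaving groups for the next step.

Step 5
Reactants: 8 trimethylsilyl 2,4,6-tris(trimethylsilyloxy)benzoate; 6 3-geranyl-4-(tert-butyldimethylsilyloxy)benzaldehyde
Product: 10 rac-2-[3-geranyl-4-(tert-butyldimethylsilyloxy)phenyl]-5,7-dihydroxy-4H-1,3-benzodioxin-4-one, via bis-TMS benzodioxinone 9 (not isolated)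
Conditions: TMSOTf (0.1 equiv), CH2Cl2, −78 → −40 °C; pyridine; then THF/pH 7 phosphate buffer, 0 °C → rt; crude product taken on at once
Reagents that add atoms: none
Why: Silyl-transfer (Noyori-type) acetalisation of a bis-silylated hydroxy acid with an aldehyde, the usual way to the dioxanones of Petasis–Ferrier sequences: TMSOTf activates the aldehyde, the silyl ester and an ortho silyl ether close the six-membered acylal with loss of hexamethyldisiloxane at a temperature where the geranyl olefins and C-alkylation of ring A should not compete, the neutral aqueous stir should hydrolyse only the labile aryl TMS ethers, and C2 forms racemic, which the key step allows.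

Step 6
Reactants: 10 rac-2-[3-geranyl-4-(tert-butyldimethylsilyloxy)phenyl]-5,7-dihydroxy-4H-1,3-benzodioxin-4-one
Product: 11 rac-2-[3-geranyl-4-(tert-butyldimethylsilyloxy)phenyl]-5,7-bis(tert-butyldimethylsilyloxy)-4H-1,3-benzodioxin-4-one
Conditions: TBSCl (3 equiv), imidazole (6 equiv), DMAP (cat.), DMF, 0 °C → rt
Reagents that add atoms: tert-butyldimethylsilyl chloride, CC(C)(C)[Si](C)(C)Cl
Why: Silylation of both phenols with excess silyl chloride and imidazole, the hydrogen-bonded 5-OH reacting last, under non-acidic conditions that should not ionise the acylal.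

Step 7
Reactants: 11 rac-2-[3-geranyl-4-(tert-butyldimethylsilyloxy)phenyl]-5,7-bis(tert-butyldimethylsilyloxy)-4H-1,3-benzodioxin-4-one
Product: 12 rac-2-[3-geranyl-4-(tert-butyldimethylsilyloxy)phenyl]-4-methylene-5,7-bis(tert-butyldimethylsilyloxy)-4H-1,3-benzodioxine
Conditions: Cp2TiMe2 (2.5 equiv), toluene/THF, pyridine (1 vol %), 65 °C, dark; filtration through basic alumina (hexane/Et3N)
Reagents that add atoms: dimethyltitanocene, C[Ti](C)(C1C=CC=C1)C1C=CC=C1
Why: Petasis methylenation, the established entry to 4-methylene-1,3-dioxanes: Cp2Ti=CH2 formed by loss of methane adds [2+2] to the lactone carbonyl and cycloreverts to the exocyclic enol ether without a tetrahedral alkoxide that could open the acylal, and the reagent is neither Lewis-acidic nor basic, so silyl ethers, acetal and trisubstituted olefins should survive.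

Step 8
Reactants: 12 rac-2-[3-geranyl-4-(tert-butyldimethylsilyloxy)phenyl]-4-methylene-5,7-bis(tert-butyldimethylsilyloxy)-4H-1,3-benzodioxine
Product: 13 (2S)-5,7-bis(tert-butyldimethylsilyloxy)-2-[3-geranyl-4-(tert-butyldimethylsilyloxy)phenyl]chroman-4-one
Conditions: the appropriate IDPi enantiomer (3,3'-aryl, N-triflyl core; 5 mol %), methallyl-TMS (10 mol %), toluene, 0.02 M, −78 → −60 °C; Et3N, −78 °C
Reagents that add atoms: none
Why: Proposed new method: the IDPi, silylated in situ to a chiral silylium Lewis acid with a confined anion, silylates the enol-ether oxygen O3 and heterolyses the C2–O3 bond, which is easy because the cation is an O-aryl oxocarbenium ion conjugated with the para-siloxy ring B and the leaving group is a neutral silyl enol ether; the tethered enol ether carbon then adds to the oxocarbenium carbon (intramolecular Mukaiyama/Prins-type step) and the silyl group passes from the new C4 carbonyl oxygen back to the anion or to the next acetal, so the net change is the [1,3] oxygen-to-carbon shift of a Petasis–Ferrier rearrangement with turnover. The closest known reaction types are the aluminium-promoted Petasis–Ferrier rearrangement of 4-methylene-1,3-dioxanes to tetrahydropyran-4-ones, the chiral phosphoric acid-catalysed (aza-)Petasis–Ferrier rearrangements of vinyl acetals and hemiaminal vinyl ethers, and IDPi-controlled additions of enol silanes to oxocarbenium ions. The pyranone ring closes 6-endo-trig at the oxocarbenium carbon (enol ether endocyclic to the forming ring) through a half-chair with the C2 aryl group pseudo-equatorial. The C2 stereocentre is set by the chiral anion, which pairs with the planar oxocarbenium ion and leaves one face open to the enol ether; because both enantiomers of 12 give the same cation, the racemate should converge on one enantiomer of 13. The step needs C- over O-recombination, ring closure over capture by water or by the electron-rich arenes and olefins, and no reopening of 13: the ortho tether makes C–C closure an intramolecular six-ring event, return at oxygen or ionisation at O1 only regenerates 12, the two ortho substituents twist the enol ether out of the plane of ring A so that its CH2 terminus lies over the cationic carbon, and the low temperature with a cold amine quench should keep the product closed.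

Step 9
Reactants: 13 (2S)-5,7-bis(tert-butyldimethylsilyloxy)-2-[3-geranyl-4-(tert-butyldimethylsilyloxy)phenyl]chroman-4-one
Product: 14 (2S)-3'-geranylnaringenin [(2S)-5,7-dihydroxy-2-(3-geranyl-4-hydroxyphenyl)chroman-4-one]
Conditions: HF·pyridine, pyridine, THF, 0 °C → rt; pH 7 buffer work-up
Reagents that add atoms: none
Why: Fluoride cleavage of the three aryl silyl ethers under acidic buffering (driven by Si–F bond formation): no phenoxide is formed, so neither enolate-triggered opening to the chalcone nor quinone-methide opening from the 4'-oxygen should racemise C2, and buffered HF should not protonate the trisubstituted olefins.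

**Compound list**

1 | 4-bromophenol | Oc1ccc(Br)cc1 | starting material
2 | geranyl bromide [(2E)-1-bromo-3,7-dimethylocta-2,6-diene] | CC(C)=CCC/C(C)=C/CBr | starting material
3 | 4-bromo-2-geranylphenol | CC(C)=CCC/C(C)=C/Cc1cc(Br)ccc1O | intermediate
4 | tert-butyl(4-bromo-2-geranylphenoxy)dimethylsilane | CC(C)=CCC/C(C)=C/Cc1cc(Br)ccc1O[Si](C)(C)C(C)(C)C | intermediate
5 | [3-geranyl-4-(tert-butyldimethylsilyloxy)phenyl]lithium | CC(C)=CCC/C(C)=C/Cc1cc([Li])ccc1O[Si](C)(C)C(C)(C)C | intermediate
6 | 3-geranyl-4-(tert-butyldimethylsilyloxy)benzaldehyde | CC(C)=CCC/C(C)=C/Cc1cc(C=O)ccc1O[Si](C)(C)C(C)(C)C | intermediate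
7 | 2,4,6-trihydroxybenzoic acid | O=C(O)c1c(O)cc(O)cc1O | starting material
8 | trimethylsilyl 2,4,6-tris(trimethylsilyloxy)benzoate | C[Si](C)(C)OC(=O)c1c(O[Si](C)(C)C)cc(O[Si](C)(C)C)cc1O[Si](C)(C)C | intermediate
9 | rac-2-[3-geranyl-4-(tert-butyldimethylsilyloxy)phenyl]-5,7-bis(trimethylsilyloxy)-4H-1,3-benzodioxin-4-one | CC(C)=CCC/C(C)=C/Cc1cc(C2OC(=O)c3c(O[Si](C)(C)C)cc(O[Si](C)(C)C)cc3O2)ccc1O[Si](C)(C)C(C)(C)C | intermediate
10 | rac-2-[3-geranyl-4-(tert-butyldimethylsilyloxy)phenyl]-5,7-dihydroxy-4H-1,3-benzodioxin-4-one | CC(C)=CCC/C(C)=C/Cc1cc(C2OC(=O)c3c(O)cc(O)cc3O2)ccc1O[Si](C)(C)C(C)(C)C | intermediate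
11 | rac-2-[3-geranyl-4-(tert-butyldimethylsilyloxy)phenyl]-5,7-bis(tert-butyldimethylsilyloxy)-4H-1,3-benzodioxin-4-one | CC(C)=CCC/C(C)=C/Cc1cc(C2OC(=O)c3c(O[Si](C)(C)C(C)(C)C)cc(O[Si](C)(C)C(C)(C)C)cc3O2)ccc1O[Si](C)(C)C(C)(C)C | intermediate
12 | rac-2-[3-geranyl-4-(tert-butyldimethylsilyloxy)phenyl]-4-methylene-5,7-bis(tert-butyldimethylsilyloxy)-4H-1,3-benzodioxine | CC(C)=CCC/C(C)=C/Cc1cc(C2OC(=C)c3c(O[Si](C)(C)C(C)(C)C)cc(O[Si](C)(C)C(C)(C)C)cc3O2)ccc1O[Si](C)(C)C(C)(C)C | intermediate
13 | (2S)-5,7-bis(tert-butyldimethylsilyloxy)-2-[3-geranyl-4-(tert-butyldimethylsilyloxy)phenyl]chroman-4-one | CC(C)=CCC/C(C)=C/Cc1cc([C@@H]2CC(=O)c3c(O[Si](C)(C)C(C)(C)C)cc(O[Si](C)(C)C(C)(C)C)cc3O2)ccc1O[Si](C)(C)C(C)(C)C | intermediate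
14 | (2S)-3'-geranylnaringenin | CC(C)=CCC/C(C)=C/Cc1cc([C@@H]2CC(=O)c3c(O)cc(O)cc3O2)ccc1O | target

**Step count and risks**

Total step count: 9. Longest linear sequence: 8 steps (steps 1, 2, 3, 5, 6, 7, 8, 9); step 4 is the one-step side branch.

Most likely to fail:

1. Step 8. The ion pair may be intercepted by traces of water and fall apart to aldehyde and hydroxyacetophenone. A loose ion pair, or closure faster than conformational equilibration of the cation, may give poor facial selectivity. The Lewis acid may also reopen the product and erode its enantiomeric purity. The fallback is the rhodium-catalysed asymmetric 1,4-addition of an arylboronic acid to a chromone (Hayashi–Miyaura type), which is known chemistry for 5,7-dioxygenated chromones. It sets out from bromide 4 and comes back to the route at 13. Bromine–lithium exchange on 4 (n-BuLi, THF, −78 °C), triisopropyl borate and aqueous NH4Cl should give [3-geranyl-4-(tert-butyldimethylsilyloxy)phenyl]boronic acid F1. Commercial 5,7-dihydroxychromone F2 is silylated (TBSCl, imidazole, DMF) to 5,7-bis(tert-butyldimethylsilyloxy)-4H-chromen-4-one F3. F1 and F3 are then joined with a hydroxorhodium(I) catalyst carrying an electron-poor atropisomeric bisphosphine (the antipode that gives 2S) in toluene/water at room temperature without added base, which should give 13 with C2 set by the ligand.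

2. Step 5. The silyl-transfer closure may stall at open-chain silyl acetals, and the activated aldehyde may alkylate the electron-rich ring A at carbon. The electron-rich acylal may also be reopened while the aryl TMS ethers are hydrolysed. The fallback replaces silyl transfer by a reversible Brønsted-acid acetal exchange that needs no silyl hydrolysis afterwards. It sets out from aldehyde 6 and acid 7 and comes back at 10, bypassing 8 and 9. Aldehyde 6 is converted with trimethyl orthoformate (PPTS cat., MeOH, rt) into 3-geranyl-4-(tert-butyldimethylsilyloxy)benzaldehyde dimethyl acetal F4. F4 is then exchanged with dried 7 (PPTS cat., DME, 4 Å molecular sieves, rt), the sieves removing methanol so that the equilibrium should settle on the six-membered acylal 10.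

3. Step 7. Methylenation may stall at the carbonyl shielded by the peri 5-silyloxy group, and the long heating may slowly ionise the acetal. The fallback moves the methylenation ahead of the TBS protection, so that the carbonyl faces only a small trimethylsilyloxy group. It sets out from 10 and comes back at 12. Compound 10 is re-silylated with N,O-bis(trimethylsilyl)acetamide to 9, which is methylenated with Cp2TiMe2 (toluene, 65 °C) to rac-2-[3-geranyl-4-(tert-butyldimethylsilyloxy)phenyl]-4-methylene-5,7-bis(trimethylsilyloxy)-4H-1,3-benzodioxine F5. Brief K2CO3/MeOH at 0 °C, basic conditions that an enol acetal tolerates, should remove the aryl TMS groups to give rac-2-[3-geranyl-4-(tert-butyldimethylsilyloxy)phenyl]-4-methylene-4H-1,3-benzodioxine-5,7-diol F6. F6 is silylated without isolation (TBSCl, imidazole, DMF) to 12; any ring-B silyl ether lost in the methanolysis is restored in the same operation.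

**Further compounds**

F1 | step 8 | [3-geranyl-4-(tert-butyldimethylsilyloxy)phenyl]boronic acid | CC(C)=CCC/C(C)=C/Cc1cc(B(O)O)ccc1O[Si](C)(C)C(C)(C)C
F2 | step 8 | 5,7-dihydroxychromone (5,7-dihydroxy-4H-chromen-4-one) | O=c1ccoc2cc(O)cc(O)c12
F3 | step 8 | 5,7-bis(tert-butyldimethylsilyloxy)-4H-chromen-4-one | O=c1ccoc2cc(O[Si](C)(C)C(C)(C)C)cc(O[Si](C)(C)C(C)(C)C)c12
F4 | step 5 | 3-geranyl-4-(tert-butyldimethylsilyloxy)benzaldehyde dimethyl acetal | CC(C)=CCC/C(C)=C/Cc1cc(C(OC)OC)ccc1O[Si](C)(C)C(C)(C)C
F5 | step 7 | rac-2-[3-geranyl-4-(tert-butyldimethylsilyloxy)phenyl]-4-methylene-5,7-bis(trimethylsilyloxy)-4H-1,3-benzodioxine | CC(C)=CCC/C(C)=C/Cc1cc(C2OC(=C)c3c(O[Si](C)(C)C)cc(O[Si](C)(C)C)cc3O2)ccc1O[Si](C)(C)C(C)(C)C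
F6 | step 7 | rac-2-[3-geranyl-4-(tert-butyldimethylsilyloxy)phenyl]-4-methylene-4H-1,3-benzodioxine-5,7-diol | CC(C)=CCC/C(C)=C/Cc1cc(C2OC(=C)c3c(O)cc(O)cc3O2)ccc1O[Si](C)(C)C(C)(C)C
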